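**Strategy.** Everything rests on disconnecting ring A at C5–C6. In ring A the three oxygen-bearing carbons (C5, C7, C8a) sit between the three carbon-substituted ones (C4a, C6, C8), the 1,3,5-trioxygenation of a cyclised polyketide, and the oxygen on C8a doubles as O1 of ring C. The precursor 17 is therefore a finished ring C: a methyl 5-aryl-4-oxo-4H-pyran-3-carboxylate whose C2 carries the prenylated ketone chain (C8, C7, C6) with the (S)-silyloxy side chain. One base-mediated intramolecular Claisen condensation joins C6 to the ester carbon C5 and aromatises to the 5,7-dihydroxy-6,8-dialkylisoflavone 18, with every carbon substituent regiochemically locked. The stereocentre is bought with (R)-2-isopropyloxirane.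

Key step: step 9

Assumption: 6 is drawn as the triketo tautomer although it should exist as a chelated enol. 11 and 17 are used as epimer mixtures at centres that are destroyed later. The single stereocentre of the target is (S) and comes unchanged from the (R)-epoxide; the descriptor changes without inversion because the CIP priorities change when the CH2 terminus becomes a carbon chain.

Step 1
Reactants: 1 2-(4-hydroxyphenyl)acetic acid
Product: 3 2-[4-(methoxymethoxy)phenyl]acetic acid, via methoxymethyl ester 2 (not isolated)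
Conditions: MeOCH2Cl (2.5 equiv), i-Pr2NEt, CH2Cl2, 0 → 23 °C; then LiOH, THF/H2O, 23 °C; aq. HCl to pH 4, 0 °C
Reagents that add atoms: chloromethyl methyl ether, COCCl
Why: Williamson-type O-alkylation protects the phenol and also esterifies the acid, and because the acyloxymethyl ester is far more base-labile than the aryl acetal, saponification should return only the free acid.

Step 2
Reactants: 3 2-[4-(methoxymethoxy)phenyl]acetic acid; 4 methyl acetoacetate
Product: 6 methyl 2-acetyl-4-[4-(methoxymethoxy)phenyl]-3-oxobutanoate, via acid chloride 5 (not isolated)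
Conditions: 1-chloro-N,N,2-trimethylprop-1-en-1-amine, CH2Cl2, 0 → 23 °C; then 4, MgCl2, pyridine, CH2Cl2, 0 → 23 °C
Reagents that add atoms: none
Why: The acid chloride is made under neutral conditions that spare the acetal and should C-acylate the magnesium chelate of the β-keto ester (soft enolisation with MgCl2 and an amine base), the chelate directing the acyl group to carbon and not to oxygen.

Step 3
Reactants: 6 methyl 2-acetyl-4-[4-(methoxymethoxy)phenyl]-3-oxobutanoate
Product: 8 methyl 5-[4-(methoxymethoxy)phenyl]-2-methyl-4-oxo-4H-pyran-3-carboxylate, via enaminone 7 (not isolated)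
Conditions: Me2NCH(OMe)2 (1.1 equiv), toluene, 60 °C; then AcOH (cat.), 60 °C
Reagents that add atoms: N,N-dimethylformamide dimethyl acetal, COC(OC)N(C)C
Why: Aminomethylenation of the most activated CH2 (benzylic, next to the chelated carbonyl) followed by addition–elimination of the acetyl enol oxygen with loss of Me2NH is the pyranone counterpart of the deoxybenzoin-to-isoflavone annulation, and a near-stoichiometric amount of acetal at moderate temperature should limit condensation at the methyl groups.

Step 4
Reactants: 9 (2R)-2-(propan-2-yl)oxirane; 10 dimethyl malonate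
Product: 11 methyl (5S)-2-oxo-5-(propan-2-yl)oxolane-3-carboxylate (C3 epimers)
Conditions: NaOMe (1.1 equiv), MeOH, 65 °C; then aq. HCl, 0 °C
Reagents that add atoms: none
Why: SN2 opening of the monosubstituted epoxide by sodium dimethyl malonate at the unhindered CH2 terminus and lactonisation in the same flask (malonate–epoxide lactone synthesis) do not touch the C–O stereocentre, so the (R)-epoxide should give the (5S)-lactone, while the new C3 centre forms without control and is removed in step 5.

Step 5
Reactants: 11 methyl (5S)-2-oxo-5-(propan-2-yl)oxolane-3-carboxylate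
Product: 12 (5S)-5-(propan-2-yl)oxolan-2-one
Conditions: LiCl, H2O, DMSO, 140 °C
Reagents that add atoms: none
Why: Krapcho dealkoxycarbonylation removes the activated methyl ester of the α-carbomethoxy lactone, and the C5 stereocentre is not enolisable and stays as set.

Step 6
Reactants: 12 (5S)-5-(propan-2-yl)oxolan-2-one
Product: 14 (4S)-4-[(tert-butyldimethylsilyl)oxy]-N-methoxy-N,5-dimethylhexanamide, via hydroxy amide 13 (not isolated)
Conditions: MeNH(OMe)·HCl, AlMe3, CH2Cl2, 0 → 23 °C; aq. KNaC4H4O6 (potassium sodium tartrate) work-up; crude 13, t-BuMe2SiCl, imidazole, DMF, 23 °C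
Reagents that add atoms: N,O-dimethylhydroxylamine hydrochloride, CNOC.Cl; tert-butyldimethylsilyl chloride, CC(C)(C)[Si](C)(C)Cl
Why: Aluminium amide aminolysis of the lactone (Weinreb amide formation by acyl–oxygen cleavage) keeps the configuration, and immediate silylation of the freed secondary alcohol prevents relactonisation and later hemiketal formation with the C7 ketone.

Step 7
Reactants: 8 methyl 5-[4-(methoxymethoxy)phenyl]-2-methyl-4-oxo-4H-pyran-3-carboxylate; 14 (4S)-4-[(tert-butyldimethylsilyl)oxy]-N-methoxy-N,5-dimethylhexanamide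
Product: 15 methyl 2-[(5S)-5-[(tert-butyldimethylsilyl)oxy]-6-methyl-2-oxoheptyl]-5-[4-(methoxymethoxy)phenyl]-4-oxo-4H-pyran-3-carboxylate
Conditions: LiN(SiMe3)2 (2.2 equiv), THF, −78 °C; then 14, −78 → −20 °C; aq. NH4Cl at −78 °C
Reagents that add atoms: none
Why: The 2-methyl group is vinylogous to both the C4 ketone and the C3 ester, so the hindered amide base should give the lateral dienolate, which is acylated at its exocyclic carbon by the Weinreb amide through a chelated tetrahedral intermediate that prevents over-addition (lateral metalation–acylation of a 2-methyl-4-pyranone).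

Step 8
Reactants: 15 methyl 2-[(5S)-5-[(tert-butyldimethylsilyl)oxy]-6-methyl-2-oxoheptyl]-5-[4-(methoxymethoxy)phenyl]-4-oxo-4H-pyran-3-carboxylate; 16 1-bromo-3-methylbut-2-ene
Product: 17 methyl 2-[(9S)-9-[(tert-butyldimethylsilyl)oxy]-2,10-dimethyl-6-oxoundec-2-en-5-yl]-5-[4-(methoxymethoxy)phenyl]-4-oxo-4H-pyran-3-carboxylate (both epimers at the prenylated carbon)
Conditions: K2CO3 (1.5 equiv), 16 (1.1 equiv), acetone, 0 → 23 °C
Reagents that add atoms: none
Why: The CH2 between the ketone and C2 of the pyranone is the most acidic site and its soft, delocalised anion should be C-alkylated by the allylic bromide in an SN2 reaction (β-dicarbonyl-type alkylation); the new stereocentre forms without control, which is harmless because step 9 destroys it.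

Step 9
Reactants: 17 methyl 2-[(9S)-9-[(tert-butyldimethylsilyl)oxy]-2,10-dimethyl-6-oxoundec-2-en-5-yl]-5-[4-(methoxymethoxy)phenyl]-4-oxo-4H-pyran-3-carboxylate
Product: 18 6-[(2S)-2-[(tert-butyldimethylsilyl)oxy]-3-methylbutyl]-5,7-dihydroxy-3-[4-(methoxymethoxy)phenyl]-8-(3-methylbut-2-en-1-yl)-4H-chromen-4-one
Conditions: 17 added to LiN(SiMe3)2 (4 equiv), THF (0.02 M), −78 → 23 °C; aq. NH4Cl
Reagents that add atoms: none
Why: Proposed new method: base first removes the doubly activated C8–H (flanked by the C7 ketone and the vinylogous pyranone ester) and then a C6–H, and the C6 carbanion, the more nucleophilic end of the dianion, adds to the C5 ester carbonyl; loss of methoxide and tautomerisation of the cyclic triketone give aromatic ring A as its bis-phenoxide. The closest known reactions are the base-mediated Claisen cyclisation of 3,5,7-triketo esters and their pyrone-masked forms to acylphloroglucinols and the analogous closure of 2-(2-oxoalkyl)benzoates to naphthalene-1,3-diols, but the closure has not been shown on a 4-pyranone-3-carboxylate. Ring A closes in a 6-(enolendo)-exo-trig mode, and the C4a=C8a double bond of ring C holds the chain and the ester cis to each other. No stereocentre is formed: C8 becomes sp2, so both epimers of 17 converge, and the silyloxy carbon is remote from every acidic site. The step needs C- over O-acylation and reaction through C6: C8 could only close a four-membered ring, the C4 carbonyl is a deactivated vinylogous ester whose attack would give a bridged aldol, and O-acylation by the C7 enolate oxygen gives an enol lactone that the released methoxide can reopen, whereas C-acylation is made irreversible by aromatisation.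

Step 10
Reactants: 18 6-[(2S)-2-[(tert-butyldimethylsilyl)oxy]-3-methylbutyl]-5,7-dihydroxy-3-[4-(methoxymethoxy)phenyl]-8-(3-methylbut-2-en-1-yl)-4H-chromen-4-one
Product: 19 6-[(2S)-2-[(tert-butyldimethylsilyl)oxy]-3-methylbutyl]-5-hydroxy-7-(methoxymethoxy)-3-[4-(methoxymethoxy)phenyl]-8-(3-methylbut-2-en-1-yl)-4H-chromen-4-one
Conditions: MeOCH2Cl (1.2 equiv), i-Pr2NEt, CH2Cl2, 0 → 23 °C
Reagents that add atoms: chloromethyl methyl ether, COCCl
Why: The 5-OH is hydrogen-bonded to the C4 carbonyl and much less nucleophilic, so Williamson-type alkylation with a small electrophile and a hindered amine should occur only at the 7-OH (chelation-controlled selective protection), giving an acetal that, unlike a 7-O-silyl ether, survives the carbonate base of step 11.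

Step 11
Reactants: 19 6-[(2S)-2-[(tert-butyldimethylsilyl)oxy]-3-methylbutyl]-5-hydroxy-7-(methoxymethoxy)-3-[4-(methoxymethoxy)phenyl]-8-(3-methylbut-2-en-1-yl)-4H-chromen-4-one
Product: 20 6-[(2S)-2-[(tert-butyldimethylsilyl)oxy]-3-methylbutyl]-5-methoxy-7-(methoxymethoxy)-3-[4-(methoxymethoxy)phenyl]-8-(3-methylbut-2-en-1-yl)-4H-chromen-4-one
Conditions: MeI (5 equiv), K2CO3 (3 equiv), DMF, 40 °C
Reagents that add atoms: iodomethane, CI
Why: With the 7-OH masked, the chelated 5-OH is the only acidic site left and should be methylated under forcing Williamson conditions, to which both acetals and the silyl ether are inert.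

Step 12
Reactants: 20 6-[(2S)-2-[(tert-butyldimethylsilyl)oxy]-3-methylbutyl]-5-methoxy-7-(methoxymethoxy)-3-[4-(methoxymethoxy)phenyl]-8-(3-methylbut-2-en-1-yl)-4H-chromen-4-one
Product: 21 7-hydroxy-6-[(2S)-2-hydroxy-3-methylbutyl]-3-(4-hydroxyphenyl)-5-methoxy-8-(3-methylbut-2-en-1-yl)-4H-chromen-4-one
Conditions: 3 M aq. HCl, MeOH, 40 °C
Reagents that add atoms: none
Why: Acid-catalysed acetal exchange removes both aryl methoxymethyl ethers and solvolysis cleaves the secondary silyl ether in one global deprotection, under conditions that should be mild enough to leave the prenyl group, the aryl methyl ether and the carbinol configuration untouched.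

**Compound list**

1 | 2-(4-hydroxyphenyl)acetic acid | OC(=O)Cc1ccc(O)cc1 | starting material
2 | methoxymethyl 2-[4-(methoxymethoxy)phenyl]acetate | COCOC(=O)Cc1ccc(OCOC)cc1 | intermediate
3 | 2-[4-(methoxymethoxy)phenyl]acetic acid | COCOc1ccc(CC(=O)O)cc1 | intermediate
4 | methyl acetoacetate | COC(=O)CC(C)=O | starting material
5 | 2-[4-(methoxymethoxy)phenyl]acetyl chloride | COCOc1ccc(CC(=O)Cl)cc1 | intermediate
6 | methyl 2-acetyl-4-[4-(methoxymethoxy)phenyl]-3-oxobutanoate | COC(=O)C(C(C)=O)C(=O)Cc1ccc(OCOC)cc1 | intermediate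
7 | methyl 2-acetyl-5-(dimethylamino)-4-[4-(methoxymethoxy)phenyl]-3-oxopent-4-enoate | COC(=O)C(C(C)=O)C(=O)C(=CN(C)C)c1ccc(OCOC)cc1 | intermediate
8 | methyl 5-[4-(methoxymethoxy)phenyl]-2-methyl-4-oxo-4H-pyran-3-carboxylate | COC(=O)c1c(C)occ(-c2ccc(OCOC)cc2)c1=O | intermediate
9 | (2R)-2-(propan-2-yl)oxirane | CC(C)[C@@H]1CO1 | starting material
10 | dimethyl malonate | COC(=O)CC(=O)OC | starting material
11 | methyl (5S)-2-oxo-5-(propan-2-yl)oxolane-3-carboxylate (C3 epimers) | COC(=O)C1C[C@@H](C(C)C)OC1=O | intermediate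
12 | (5S)-5-(propan-2-yl)oxolan-2-one | O=C1CC[C@@H](C(C)C)O1 | intermediate
13 | (4S)-4-hydroxy-N-methoxy-N,5-dimethylhexanamide | CON(C)C(=O)CC[C@H](O)C(C)C | intermediate
14 | (4S)-4-[(tert-butyldimethylsilyl)oxy]-N-methoxy-N,5-dimethylhexanamide | CON(C)C(=O)CC[C@H](O[Si](C)(C)C(C)(C)C)C(C)C | intermediate
15 | methyl 2-[(5S)-5-[(tert-butyldimethylsilyl)oxy]-6-methyl-2-oxoheptyl]-5-[4-(methoxymethoxy)phenyl]-4-oxo-4H-pyran-3-carboxylate | COC(=O)c1c(CC(=O)CC[C@H](O[Si](C)(C)C(C)(C)C)C(C)C)occ(-c2ccc(OCOC)cc2)c1=O | intermediate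
16 | 1-bromo-3-methylbut-2-ene | CC(C)=CCBr | starting material
17 | methyl 2-[(9S)-9-[(tert-butyldimethylsilyl)oxy]-2,10-dimethyl-6-oxoundec-2-en-5-yl]-5-[4-(methoxymethoxy)phenyl]-4-oxo-4H-pyran-3-carboxylate (both epimers at the prenylated carbon) | COC(=O)c1c(C(CC=C(C)C)C(=O)CC[C@H](O[Si](C)(C)C(C)(C)C)C(C)C)occ(-c2ccc(OCOC)cc2)c1=O | intermediate
18 | 6-[(2S)-2-[(tert-butyldimethylsilyl)oxy]-3-methylbutyl]-5,7-dihydroxy-3-[4-(methoxymethoxy)phenyl]-8-(3-methylbut-2-en-1-yl)-4H-chromen-4-one | Oc1c(C[C@H](O[Si](C)(C)C(C)(C)C)C(C)C)c(O)c(CC=C(C)C)c2occ(-c3ccc(OCOC)cc3)c(=O)c12 | intermediate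
19 | 6-[(2S)-2-[(tert-butyldimethylsilyl)oxy]-3-methylbutyl]-5-hydroxy-7-(methoxymethoxy)-3-[4-(methoxymethoxy)phenyl]-8-(3-methylbut-2-en-1-yl)-4H-chromen-4-one | Oc1c(C[C@H](O[Si](C)(C)C(C)(C)C)C(C)C)c(OCOC)c(CC=C(C)C)c2occ(-c3ccc(OCOC)cc3)c(=O)c12 | intermediate
20 | 6-[(2S)-2-[(tert-butyldimethylsilyl)oxy]-3-methylbutyl]-5-methoxy-7-(methoxymethoxy)-3-[4-(methoxymethoxy)phenyl]-8-(3-methylbut-2-en-1-yl)-4H-chromen-4-one | COc1c(C[C@H](O[Si](C)(C)C(C)(C)C)C(C)C)c(OCOC)c(CC=C(C)C)c2occ(-c3ccc(OCOC)cc3)c(=O)c12 | intermediate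
21 | 7-hydroxy-6-[(2S)-2-hydroxy-3-methylbutyl]-3-(4-hydroxyphenyl)-5-methoxy-8-(3-methylbut-2-en-1-yl)-4H-chromen-4-one | COc1c(C[C@H](O)C(C)C)c(O)c(CC=C(C)C)c2occ(-c3ccc(O)cc3)c(=O)c12 | target

**Step count.** Total: 12 steps. Longest linear sequence: 9 steps (9 → 21 through steps 4–12; the line from 1 through steps 1–3 and 7–12 is equally long).

**Steps most likely to fail**

Step 9 (key step). The ester may stay inert because the first deprotonation delocalises charge onto it, the second deprotonation may be incomplete, or the C7 enolate oxygen may acylate and stall at the enol lactone. The fallback uses only known chemistry: ring A is taken from an arene by three directed ortho-metalations and ring C is closed last. It sets out from 16 (using 9 and 3 as the other route compounds) and comes back at the target 21.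
- Commercial 5-methoxyresorcinol would be protected (MeOCH2Cl, i-Pr2NEt) as 1-methoxy-3,5-bis(methoxymethoxy)benzene F1.
- Lithiation between the two acetal groups (n-BuLi, THF, 0 °C), transmetalation with CuI and allylation with 16 should give 5-methoxy-1,3-bis(methoxymethoxy)-2-(3-methylbut-2-en-1-yl)benzene F2.
- A second lithiation at one of the two equivalent positions between OMe and the acetal, then BF3·OEt2-promoted opening of epoxide 9 at its CH2 terminus (−78 °C), should give (2S)-1-[6-methoxy-2,4-bis(methoxymethoxy)-3-(3-methylbut-2-en-1-yl)phenyl]-3-methylbutan-2-ol F3 with the configuration retained.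
- Silylation (t-BuMe2SiCl, imidazole) would give the silyl ether tert-butyl{[(2S)-1-[6-methoxy-2,4-bis(methoxymethoxy)-3-(3-methylbut-2-en-1-yl)phenyl]-3-methylbutan-2-yl]oxy}dimethylsilane F4.
- Lithiation of the last ring position and acylation with N-methoxy-2-[4-(methoxymethoxy)phenyl]-N-methylacetamide F5 (from 3, 1,1'-carbonyldiimidazole, MeNH(OMe)·HCl) should give the hexasubstituted deoxybenzoin 1-[3-[(2S)-2-[(tert-butyldimethylsilyl)oxy]-3-methylbutyl]-2-methoxy-4,6-bis(methoxymethoxy)-5-(3-methylbut-2-en-1-yl)phenyl]-2-[4-(methoxymethoxy)phenyl]ethan-1-one F6.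
- HCl in MeOH would remove the three acetals and the silyl group to give 1-[2,4-dihydroxy-5-[(2S)-2-hydroxy-3-methylbutyl]-6-methoxy-3-(3-methylbut-2-en-1-yl)phenyl]-2-(4-hydroxyphenyl)ethan-1-one F7.
- The classical isoflavone closure with Me2NCH(OMe)2 (THF, 60 °C) can use only the single hydroxyl ortho to the ketone, which fixes the 5-OMe, C6 chain and C8 prenyl pattern, and should give 21.

Step 7. The stabilised dienolate may be too weak a nucleophile for the amide, may self-condense through its ester, or the product may cyclise early under the excess base. The fallback replaces acylation by aldol addition and oxidation; it sets out from 14 and comes back at 15.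
- i-Bu2AlH (THF, −78 °C) would reduce 14 to (4S)-4-[(tert-butyldimethylsilyl)oxy]-5-methylhexanal F8.
- The lithium dienolate of 8 (LiN(SiMe3)2, −78 °C) should add to this much more electrophilic partner to give methyl 2-[(5S)-5-[(tert-butyldimethylsilyl)oxy]-2-hydroxy-6-methylheptyl]-5-[4-(methoxymethoxy)phenyl]-4-oxo-4H-pyran-3-carboxylate F9 (both carbinol epimers).
- Dess–Martin periodinane (NaHCO3-buffered, CH2Cl2) should oxidise F9 to 15.

Step 8. O-alkylation of the ambident anion, double alkylation, or enol-lactone formation of 15 during prolonged exposure to base may compete. The fallback reverses the order of the two C–C bond formations so that no ketone enolate is ever alkylated; it sets out from 8 and comes back at 17.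
- The lithium dienolate of 8 would be alkylated with 16 (LiN(SiMe3)2, THF, −78 °C) to give methyl 5-[4-(methoxymethoxy)phenyl]-2-(4-methylpent-3-en-1-yl)-4-oxo-4H-pyran-3-carboxylate F10.
- The remaining lateral CH2 of F10 would be deprotonated in the same way and acylated with 14, giving 17 directly.

**Further compounds**

F1 | step 9 | 1-methoxy-3,5-bis(methoxymethoxy)benzene | COCOc1cc(OC)cc(OCOC)c1
F2 | step 9 | 5-methoxy-1,3-bis(methoxymethoxy)-2-(3-methylbut-2-en-1-yl)benzene | COCOc1cc(OC)cc(OCOC)c1CC=C(C)C
F3 | step 9 | (2S)-1-[6-methoxy-2,4-bis(methoxymethoxy)-3-(3-methylbut-2-en-1-yl)phenyl]-3-methylbutan-2-ol | COc1cc(OCOC)c(CC=C(C)C)c(OCOC)c1C[C@H](O)C(C)C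
F4 | step 9 | tert-butyl{[(2S)-1-[6-methoxy-2,4-bis(methoxymethoxy)-3-(3-methylbut-2-en-1-yl)phenyl]-3-methylbutan-2-yl]oxy}dimethylsilane | COc1cc(OCOC)c(CC=C(C)C)c(OCOC)c1C[C@H](O[Si](C)(C)C(C)(C)C)C(C)C
F5 | step 9 | N-methoxy-2-[4-(methoxymethoxy)phenyl]-N-methylacetamide | CON(C)C(=O)Cc1ccc(OCOC)cc1
F6 | step 9 | 1-[3-[(2S)-2-[(tert-butyldimethylsilyl)oxy]-3-methylbutyl]-2-methoxy-4,6-bis(methoxymethoxy)-5-(3-methylbut-2-en-1-yl)phenyl]-2-[4-(methoxymethoxy)phenyl]ethan-1-one | COc1c(C(=O)Cc2ccc(OCOC)cc2)c(OCOC)c(CC=C(C)C)c(OCOC)c1C[C@H](O[Si](C)(C)C(C)(C)C)C(C)C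
F7 | step 9 | 1-[2,4-dihydroxy-5-[(2S)-2-hydroxy-3-methylbutyl]-6-methoxy-3-(3-methylbut-2-en-1-yl)phenyl]-2-(4-hydroxyphenyl)ethan-1-one | COc1c(C(=O)Cc2ccc(O)cc2)c(O)c(CC=C(C)C)c(O)c1C[C@H](O)C(C)C
F8 | step 7 | (4S)-4-[(tert-butyldimethylsilyl)oxy]-5-methylhexanal | O=CCC[C@H](O[Si](C)(C)C(C)(C)C)C(C)C
F9 | step 7 | methyl 2-[(5S)-5-[(tert-butyldimethylsilyl)oxy]-2-hydroxy-6-methylheptyl]-5-[4-(methoxymethoxy)phenyl]-4-oxo-4H-pyran-3-carboxylate | COC(=O)c1c(CC(O)CC[C@H](O[Si](C)(C)C(C)(C)C)C(C)C)occ(-c2ccc(OCOC)cc2)c1=O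
F10 | step 8 | methyl 5-[4-(methoxymethoxy)phenyl]-2-(4-methylpent-3-en-1-yl)-4-oxo-4H-pyran-3-carboxylate | COC(=O)c1c(CCC=C(C)C)occ(-c2ccc(OCOC)cc2)c1=O
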